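A run cannot convert more substrate than its limiting reagent allows, which for the theta run meant 54.3%, and the theta run levelled off lower still, at 38.0% in its last reading.

| setting | theta | delta | flask |
|---|---|---|---|
| left-handed substrate | 0.23 M | 0.23 M | 0.23 M |
| right-handed substrate | 0.23 M | 0.23 M | 0.23 M |
| reagent | 0.25 M | 1 M | 0.506 M |
| racemization catalyst | 0.78 mM | 0.78 mM | 0.78 mM |
| remark | run made earlier | run made earlier |  |
| time |  |  | 3.0 min |

- theta (time / s: left-handed product / %, right-handed product / %): 10.0: 6, 6; 25.0: 17, 6; 50.0: 19, 9; 80.0: 24, 13; 120: 26, 12
- delta (time / s: left-handed product / %, right-handed product / %): 20.0: 29, 18; 40.0: 41, 25; 60.0: 46, 32; 80.0: 42, 32; 120: 50, 34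

(each reading ± 2 percentage points)

- left-handed product and right-handed product together, in percent of the left-handed substrate and right-handed substrate charged together, at 3.0 min
- excess of left-handed product over right-handed product in the product at 3.0 min
- whether the exchange between left-handed substrate and right-handed substrate keeps pace with the reaction: how far the product's excess at 3.0 min gets from its value without exchange to its value with instant exchange (above 80% keeps pace, below 20% hardly takes part, else lags behind)

- reagent is single-handed; left-handed substrate and right-handed substrate are mirror images of each other, charged as a racemate, each of them at the stated concentration
- an excess is below zero if the other one leads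
- the handed part of reagent does not stay in what it makes, so the products of the two hands are mirror images too

The delta run's product read 84.0% at its last reading, yet the delta run's reagent charge was 4.00 times the theta run's, a larger factor than the 2.21 between their products.

I took the last readings as the point where the reagent had gone, and asked where it went. The share of the charge that ended in product read 69.9% in theta and 38.6% in delta. So the waste ratio, reagent lost for each reagent turned into product, read 0.430 and 1.59, a rise of 3.70 times. With the substrate charge held, a rise close to that of the reagent charge is what a loss of second order in [reagent] gives against a product step of first order. I therefore carried g, the waste ratio divided by the charged [reagent], pooled from both runs as 1.61 M⁻¹.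

For the flask this gave a waste ratio of 0.817, so 55.0% of its reagent in product and, with the reagent assumed gone, my yield of 60.5%.

The forecast, holding that “the reagent is dying rather than simply being used up”, gave a yield of 60%, an excess of 26%, and exchange that hardly takes part.

The flask gave a yield of 67.6%, an excess of 23.2%, and exchange that lags behind, 59% of the way to its instant-exchange value.

    left-handed substrate + racemization catalyst ⇌ right-handed substrate + racemization catalyst, rate k1*[racemization catalyst]*[left-handed substrate] forward; the back reaction follows from the equilibrium constant (k = 45.0 M⁻¹ s⁻¹)
    reagent + right-handed substrate → right-handed product (k = 0.0440 M⁻¹ s⁻¹)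
    reagent + left-handed substrate → left-handed product (k = 0.0790 M⁻¹ s⁻¹)
    2 reagent → self-condensation product (k = 0.0230 M⁻¹ s⁻¹)
    reagent + racemization catalyst → spent catalyst A (k = 0.0350 M⁻¹ s⁻¹)
    2 racemization catalyst → spent catalyst B (k = 9.90 M⁻¹ s⁻¹)

At the start, the flask's reagent went to self-condensation product at 0.823 of the rate at which it went to the two products together. With 4.3% of its reagent left at 3.00 min, the flask's waste ratio was 0.557, so g stood at 1.10 M⁻¹, lower than my pooled value. Carried to the same flask charged with 0.13 M of reagent, of which 1.4% was left, this g gives a waste ratio of 0.143 and a yield of 24.4%, beside the 25.0% that flask gave.

All runs stem from a simulated flask on assumed constants, and the scatter is random.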